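Less X through less L is impossible to read out of these runs: the west run, with 0.20 M of L, ends at 27.0 % X, and the north-west run, with 0.10 M, ends at 28.6 %.

| flask | L | J | Q | remark | time |
|---|---|---|---|---|---|
| west | 0.20 M | 0.22 M | 2 mM | run made earlier |  |
| north-west | 0.10 M | 0.22 M | 2 mM | run made earlier |  |
| east | 0.15 M | 0.22 M | 2 mM | run made earlier |  |
| Thursday's | 0.20 M | 0.220 M | 2.0 mM | everything together at the start | 15 h |
| Wednesday's | 0.20 M | 0.220 M (fed, over 12 h) | 2.0 mM | all else is in the flask from the start; the feed brings no volume worth counting | 15 h |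
| Friday's | 0.20 M (fed, over 12 h) | 0.220 M | 2.0 mM | all else is in the flask from the start; the feed brings no volume worth counting | 15 h |

- west (time / h: D / %, X / %): 1.33: 0.8, 19.5; 4.00: 4.6, 25.6; 8.00: 11.8, 26.9; 10.0: 14.9, 27.2; 15.0: 21.4, 27.0
- north-west (time / h: D / %, X / %): 1.00: 0.5, 16.8; 2.00: 1.0, 24.6; 3.00: 3.5, 27.5; 6.00: 9.7, 27.9; 12.0: 20.7, 28.6
- east (time / h: D / %, X / %): 1.00: 0.4, 16.4; 3.00: 3.6, 25.9; 6.00: 8.6, 27.5; 8.00: 13.3, 27.3; 12.0: 19.5, 27.5

(scatter of a reading: 0.3 percentage points)



1. which flask leads in share of D in D plus X ("all alike" within 1.5 percentage points) (Thursday's / Wednesday's / Friday's / all alike)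
2. share of D in D plus X at the end, Thursday's
3. share of D in D plus X at the end, Wednesday's
4. share of D in D plus X at the end, Friday's

*When does X stop?* Early: by 1.00 h the north-west run already holds 16.8 % X of its final 28.6 %, and later D grows while X stands still. So control changes hands within the first 3.00 h, by when the north-west run holds 27.5 % X.

*What carries over?* The burst odds: X made over the L that went elsewhere, 0.370 in the west run. The plateaus suggest that these odds hardly follow L.

*And J? It was never varied.* True, that is the weak spot. The plateau creeps up as L falls and less J is used, so I assume that X needs J. I therefore divide by J and get κ, the burst odds per mole per litre of J, a selectivity factor: 1.68 L mol⁻¹.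

*Wednesday's?* At 1.00 h the feed has brought 0.0183 M of J, so the odds are 0.0308 and X is 2.99 %.

*Friday's?* J starts as charged, and I take the plateaus to say that L hardly counts, so I reckon X near 27.0 %; but no run so far fed L, so this is a guess.

*And D?* I assume the west run's 21.4 % for each flask. Thursday's and Friday's then share 44.2 %, and Wednesday's 87.7 %, more than either.

The forecast gives Thursday's 44.2 %, Wednesday's 87 % and Friday's 89 %, names Friday's as leader and holds that “Feeding L keeps L low during the burst”, so it parts from my reckoning on Friday's.

The flasks give 44.4 % for Thursday's, 86.7 % for Wednesday's and 47.5 % for Friday's, so Wednesday's leads. Wednesday's ended with 3.67 % X, against 26.8 % in Thursday's.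

    L + J → X (k = 0.0170 L mol⁻¹ min⁻¹)
    L + Z → Z + G (k = 7.10 L mol⁻¹ min⁻¹)
    J + Z + G → Z + D (k = 1.50 L² mol⁻² min⁻¹)
    Q → Z (k = 0.0230 min⁻¹)

On Friday's mean J of 0.195 M, κ gives odds of 0.327, so X of 24.7 %, above the 18.9 % found.

Take Thursday's flask with 0.37 M of J: κ gives odds of 0.622, so X of 38.3 %. The computed flask ends at 39.7 % X.

All runs come from a simulation for substances that don't exist.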